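The route rests on cutting the C(sp3)–C(sp2) bond between the second side-chain methylene and the first olefinic CH, inside the 1,5-diene that links ring olefin C4=C5 of the dihydropyran to the chain. One operation, hydroboration of a 5-vinyl-3,6-dihydro-2H-pyran followed by B-alkyl Suzuki–Miyaura coupling with a C14 (E)-vinyl iodide, turns the conjugated vinyl group into the nucleophilic homoallylic carbon and joins both halves with retention of olefin geometry. The precursor is a cyclic 1,3-diene made by ring-closing enyne metathesis; it carries the acrylic acid masked as a silylalkyne, unmasked at the end by Markovnikov hydroxycarbonylation. C2 comes from a Brown allylation.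

Key step: step 6

Assumption: (5E)-geranylacetone of high isomeric purity, 3-(triisopropylsilyl)propynal, propargyl bromide and (−)-Ipc2BOMe are taken as commercial; the pyran ring is numbered O1, C2 (stereocentre), C3, C4=C5, C6 throughout.

Step 1
Reactants: 1 3-(triisopropylsilyl)prop-2-ynal
Product: 3 (3S)-1-(triisopropylsilyl)hex-5-en-1-yn-3-ol, via diisopinocampheylborinate ester 2 (not isolated)
Conditions: (−)-Ipc2BOMe, allylMgBr, Et2O, 0 °C to rt; then 1, −100 °C to −78 °C; then NaOH, H2O2, 0 °C to rt
Reagents that add atoms: allylmagnesium bromide, C=CC[Mg]Br, whose allyl group is delivered through (−)-B-allyldiisopinocampheylborane, C=CCB([C@@H]1C[C@@H]2C[C@H]([C@H]1C)C2(C)C)[C@@H]1C[C@@H]2C[C@H]([C@H]1C)C2(C)C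
Why: Brown asymmetric allylboration through a closed chair (Zimmerman–Traxler) transition state, in which the isopinocampheyl groups of the (+)-α-pinene-derived reagent direct allyl transfer to the Si face of the ynal; this should set C2 as (S) because the alkynyl group outranks the allyl CH2, and oxidative work-up cleaves borinate 2.

Step 2
Reactants: 3 (3S)-1-(triisopropylsilyl)hex-5-en-1-yn-3-ol; 4 propargyl bromide
Product: 5 triisopropyl[(3S)-3-(prop-2-yn-1-yloxy)hex-5-en-1-yn-1-yl]silane
Conditions: NaH, Bu4NI (cat.), THF, 0 °C to rt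
Reagents that add atoms: propargyl bromide (compound 4), C#CCBr
Why: Williamson etherification of the sodium alkoxide with the reactive propargylic bromide; the stereocentre is not touched and the bulky triisopropylsilyl group keeps the internal alkyne inert to base.

Step 3
Reactants: 5 triisopropyl[(3S)-3-(prop-2-yn-1-yloxy)hex-5-en-1-yn-1-yl]silane
Product: 6 triisopropyl{[(2S)-5-vinyl-3,6-dihydro-2H-pyran-2-yl]ethynyl}silane
Conditions: first-generation Grubbs catalyst RuCl2(PCy3)2(=CHPh) (5 mol%), ethylene (1 atm), CH2Cl2, rt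
Reagents that add atoms: none
Why: Ring-closing enyne metathesis of the 1,7-enyne in the exo mode (ethylene only sustains the ruthenium methylidene carrier) should give, in a net isomerization, the six-membered ring with olefin C4=C5 and a vinyl group on C5, while the hindered silylated alkyne does not engage and C2 is untouched.

Step 4
Reactants: 7 (5E)-geranylacetone
Product: 9 (5E)-6,10-dimethylundeca-5,9-dien-1-yne, via enol phosphate 8 (not isolated)
Conditions: LiN(iPr)2 (LDA), THF, −78 °C; ClP(O)(OEt)2, −78 °C to rt; then LiN(iPr)2 (2.3 equiv), −78 °C to rt; aq. NH4Cl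
Reagents that add atoms: none
Why: Kinetic enolate formation at the methyl group, O-phosphorylation and double-base elimination of the terminal enol phosphate (methyl ketone to terminal alkyne conversion) should give the enyne without touching the trisubstituted (E)-olefin.

Step 5
Reactants: 9 (5E)-6,10-dimethylundeca-5,9-dien-1-yne
Product: 11 (1E,5E)-1-iodo-2,6,10-trimethylundeca-1,5,9-triene, via vinylalane 10 (not isolated)
Conditions: Me3Al, Cp2ZrCl2 (0.25 equiv), CH2Cl2, rt; then I2, THF, −30 °C to 0 °C
Reagents that add atoms: trimethylaluminium, C[Al](C)C; iodine, II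
Why: Zirconium-catalysed carboalumination (Negishi methylalumination) adds methyl and aluminium syn across the terminal alkyne with aluminium on the terminal carbon, and iodinolysis of the C–Al bond with retention should give the (E)-vinyl iodide that fixes the geometry of the first side-chain olefin.

Step 6
Reactants: 6 triisopropyl{[(2S)-5-vinyl-3,6-dihydro-2H-pyran-2-yl]ethynyl}silane; 11 (1E,5E)-1-iodo-2,6,10-trimethylundeca-1,5,9-triene
Product: 13 triisopropyl{[(2S)-5-((3E,7E)-4,8,12-trimethyltrideca-3,7,11-trien-1-yl)-3,6-dihydro-2H-pyran-2-yl]ethynyl}silane, via B-alkyl-9-BBN 12 (not isolated)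
Conditions: 6 (1.3 equiv), 9-BBN, THF, 0 °C to rt; then 11, PdCl2(dppf) (5 mol%), AsPh3, Cs2CO3, DMF/H2O, rt
Reagents that add atoms: none
Why: 9-BBN should add across the terminal C=C of the conjugated vinyl group in a four-centre syn, anti-Markovnikov fashion to give the homoallylic borane 12; zerovalent palladium inserts into the C–I bond of 11, the base-activated borate transfers its primary alkyl group to divalent palladium, and reductive elimination forms the CH2–CH= bond with retention of the (E) geometry. The closest known reaction type is the B-alkyl Suzuki–Miyaura coupling of a 9-BBN adduct with an alkenyl iodide. No ring is closed and no stereocentre is created; the olefin geometry is set beforehand by the syn carboalumination in step 5, and C2 is remote and untouched. The step needs chemoselective monohydroboration of the vinyl group over the trisubstituted ring olefin C4=C5 and the alkyne, with boron on the terminal carbon and not the allylic one. The steric demand of 9-BBN, the hindered triisopropylsilyl-capped alkyne and the fact that only trisubstituted or internal π bonds remain after the first addition should secure this, and the acrylic acid is absent at this stage so no electron-poor olefin competes. The primary, unbranched B-alkyl group transfers faster than the secondary bicyclic B–C bonds, so only the side chain is delivered.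

Step 7
Reactants: 13 triisopropyl{[(2S)-5-((3E,7E)-4,8,12-trimethyltrideca-3,7,11-trien-1-yl)-3,6-dihydro-2H-pyran-2-yl]ethynyl}silane
Product: 14 (2S)-2-ethynyl-5-[(3E,7E)-4,8,12-trimethyltrideca-3,7,11-trien-1-yl]-3,6-dihydro-2H-pyran
Conditions: Bu4NF (TBAF), THF, 0 °C to rt
Reagents that add atoms: none
Why: Fluoride-induced protodesilylation of the alkynylsilane, which leaves the ethers, the olefins and the C2 stereocentre unaffected.

Step 8
Reactants: 14 (2S)-2-ethynyl-5-[(3E,7E)-4,8,12-trimethyltrideca-3,7,11-trien-1-yl]-3,6-dihydro-2H-pyran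
Product: 15 2-[(2S)-5-((3E,7E)-4,8,12-trimethyltrideca-3,7,11-trien-1-yl)-3,6-dihydro-2H-pyran-2-yl]prop-2-enoic acid
Conditions: Pd(OAc)2 (2 mol%), 2-(diphenylphosphino)pyridine (excess over acid), CH3SO3H (cat.), CO (20 bar), H2O (10 equiv), THF, 50 °C
Reagents that add atoms: carbon monoxide, [C-]#[O+]; water, O
Why: Palladium-catalysed Markovnikov hydroxycarbonylation (hydrocarboxylation) of a terminal alkyne, in which the Pd–H/2-pyridylphosphine catalyst delivers the carboxyl group to the internal alkyne carbon and hydrogen to the terminus to give the 2-substituted acrylic acid directly, while the trisubstituted olefins should not insert under these buffered conditions and C2 carries no acidic or ionizable bond.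

Compound list
1 | 3-(triisopropylsilyl)prop-2-ynal | O=CC#C[Si](C(C)C)(C(C)C)C(C)C | starting material
2 | (3S)-1-(triisopropylsilyl)hex-5-en-1-yn-3-yl diisopinocampheylborinate | C=CC[C@H](OB([C@@H]1C[C@@H]2C[C@H]([C@H]1C)C2(C)C)[C@@H]1C[C@@H]2C[C@H]([C@H]1C)C2(C)C)C#C[Si](C(C)C)(C(C)C)C(C)C | intermediate
3 | (3S)-1-(triisopropylsilyl)hex-5-en-1-yn-3-ol | C=CC[C@H](O)C#C[Si](C(C)C)(C(C)C)C(C)C | intermediate
4 | propargyl bromide (3-bromoprop-1-yne) | C#CCBr | starting material
5 | triisopropyl[(3S)-3-(prop-2-yn-1-yloxy)hex-5-en-1-yn-1-yl]silane | C=CC[C@H](OCC#C)C#C[Si](C(C)C)(C(C)C)C(C)C | intermediate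
6 | triisopropyl{[(2S)-5-vinyl-3,6-dihydro-2H-pyran-2-yl]ethynyl}silane | CC(C)[Si](C(C)C)(C(C)C)C#C[C@@H]1CC=C(C=C)CO1 | intermediate
7 | (5E)-geranylacetone, (5E)-6,10-dimethylundeca-5,9-dien-2-one | CC(=O)CC/C=C(\C)CCC=C(C)C | starting material
8 | diethyl (5E)-6,10-dimethylundeca-1,5,9-trien-2-yl phosphate | C=C(OP(=O)(OCC)OCC)CC/C=C(\C)CCC=C(C)C | intermediate
9 | (5E)-6,10-dimethylundeca-5,9-dien-1-yne | C#CCC/C=C(\C)CCC=C(C)C | intermediate
10 | dimethyl[(1E,5E)-2,6,10-trimethylundeca-1,5,9-trien-1-yl]alane | C[Al](C)/C=C(\C)CC/C=C(\C)CCC=C(C)C | intermediate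
11 | (1E,5E)-1-iodo-2,6,10-trimethylundeca-1,5,9-triene | I/C=C(\C)CC/C=C(\C)CCC=C(C)C | intermediate
12 | 9-{2-[(2S)-2-((triisopropylsilyl)ethynyl)-3,6-dihydro-2H-pyran-5-yl]ethyl}-9-borabicyclo[3.3.1]nonane | CC(C)[Si](C(C)C)(C(C)C)C#C[C@@H]1CC=C(CCB2C3CCCC2CCC3)CO1 | intermediate
13 | triisopropyl{[(2S)-5-((3E,7E)-4,8,12-trimethyltrideca-3,7,11-trien-1-yl)-3,6-dihydro-2H-pyran-2-yl]ethynyl}silane | CC(C)[Si](C(C)C)(C(C)C)C#C[C@@H]1CC=C(CC/C=C(\C)CC/C=C(\C)CCC=C(C)C)CO1 | intermediate
14 | (2S)-2-ethynyl-5-[(3E,7E)-4,8,12-trimethyltrideca-3,7,11-trien-1-yl]-3,6-dihydro-2H-pyran | C#C[C@@H]1CC=C(CC/C=C(\C)CC/C=C(\C)CCC=C(C)C)CO1 | intermediate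
15 | 2-[(2S)-5-((3E,7E)-4,8,12-trimethyltrideca-3,7,11-trien-1-yl)-3,6-dihydro-2H-pyran-2-yl]prop-2-enoic acid | C=C(C(=O)O)[C@@H]1CC=C(CC/C=C(\C)CC/C=C(\C)CCC=C(C)C)CO1 | target

Total step count: 8
Longest linear sequence: 6 steps (steps 1, 2, 3, 6, 7, 8)

Steps most likely to fail

Step 6 (key step). Transfer of the homoallylic alkyl group from boron to palladium may be slow, so that protodeboronation of the borane and reduction or homocoupling of the vinyl iodide outrun the cross-coupling. By-products of an incomplete or unselective hydroboration would also be carried straight into the coupling. The fallback sets out from 6 and comes back at 13, separating the two events and changing the transmetalating metal. Hydroboration of 6 with 9-BBN and oxidative work-up (NaBO3·4H2O) should give the primary alcohol 2-{(2S)-2-[(triisopropylsilyl)ethynyl]-3,6-dihydro-2H-pyran-5-yl}ethan-1-ol F1, which can be purified. Appel iodination (I2, PPh3, imidazole, CH2Cl2) should give {[(2S)-5-(2-iodoethyl)-3,6-dihydro-2H-pyran-2-yl]ethynyl}triisopropylsilane F2. Zinc insertion (Zn dust, LiCl, THF) should give iodo{2-[(2S)-2-((triisopropylsilyl)ethynyl)-3,6-dihydro-2H-pyran-5-yl]ethyl}zinc F3, which is not isolated. Negishi coupling of this reagent with 11 under Pd(PPh3)4 in THF should then return 13.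

Step 8. The branched selectivity of the carbonylation may erode next to the α-branched ether carbon, and palladium hydride or the acid co-catalyst may cause migration or cyclization of the trisubstituted olefins. The fallback sets out from 14 and comes back at 15 without acid or carbon monoxide. Hydrostannation with Bu3SnH under Mo(CO)3(CNtBu)3 catalysis (THF, 55 °C), which is selective for the carbon next to a propargylic ether, should give tributyl{1-[(2S)-5-((3E,7E)-4,8,12-trimethyltrideca-3,7,11-trien-1-yl)-3,6-dihydro-2H-pyran-2-yl]vinyl}stannane F4. Tin–lithium exchange with n-BuLi in THF at −78 °C should give {1-[(2S)-5-((3E,7E)-4,8,12-trimethyltrideca-3,7,11-trien-1-yl)-3,6-dihydro-2H-pyran-2-yl]vinyl}lithium F5, which is not isolated. It is quenched at once with CO2 and acidified on work-up to give 15.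

Step 3. The enyne may close in the endo mode to a seven-membered ring diene, or the 1,3-diene product may be consumed by secondary metathesis (dimerization through its vinyl group). The fallback sets out from 3 and comes back at 6, closing the ring by olefin metathesis and attaching the vinyl group afterwards. Alkylation of 3 with 2,3-dichloropropene (NaH, NaI cat., THF) should give {(3S)-3-[(2-chloroprop-2-en-1-yl)oxy]hex-5-en-1-yn-1-yl}triisopropylsilane F6. Ring-closing metathesis with the second-generation Grubbs catalyst RuCl2(H2IMes)(PCy3)(=CHPh) in toluene at 80 °C should give {[(2S)-5-chloro-3,6-dihydro-2H-pyran-2-yl]ethynyl}triisopropylsilane F7. Stille coupling with tributyl(vinyl)stannane (Pd2(dba)3, P(t-Bu)3, CsF, dioxane, 100 °C) should then give 6.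

Further compounds
F1 | step 6 | 2-{(2S)-2-[(triisopropylsilyl)ethynyl]-3,6-dihydro-2H-pyran-5-yl}ethan-1-ol | CC(C)[Si](C(C)C)(C(C)C)C#C[C@@H]1CC=C(CCO)CO1
F2 | step 6 | {[(2S)-5-(2-iodoethyl)-3,6-dihydro-2H-pyran-2-yl]ethynyl}triisopropylsilane | CC(C)[Si](C(C)C)(C(C)C)C#C[C@@H]1CC=C(CCI)CO1
F3 | step 6 | iodo{2-[(2S)-2-((triisopropylsilyl)ethynyl)-3,6-dihydro-2H-pyran-5-yl]ethyl}zinc | CC(C)[Si](C(C)C)(C(C)C)C#C[C@@H]1CC=C(CC[Zn]I)CO1
F4 | step 8 | tributyl{1-[(2S)-5-((3E,7E)-4,8,12-trimethyltrideca-3,7,11-trien-1-yl)-3,6-dihydro-2H-pyran-2-yl]vinyl}stannane | C=C([Sn](CCCC)(CCCC)CCCC)[C@@H]1CC=C(CC/C=C(\C)CC/C=C(\C)CCC=C(C)C)CO1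
F5 | step 8 | {1-[(2S)-5-((3E,7E)-4,8,12-trimethyltrideca-3,7,11-trien-1-yl)-3,6-dihydro-2H-pyran-2-yl]vinyl}lithium | [Li]C(=C)[C@@H]1CC=C(CC/C=C(\C)CC/C=C(\C)CCC=C(C)C)CO1
F6 | step 3 | {(3S)-3-[(2-chloroprop-2-en-1-yl)oxy]hex-5-en-1-yn-1-yl}triisopropylsilane | C=CC[C@H](OCC(Cl)=C)C#C[Si](C(C)C)(C(C)C)C(C)C
F7 | step 3 | {[(2S)-5-chloro-3,6-dihydro-2H-pyran-2-yl]ethynyl}triisopropylsilane | CC(C)[Si](C(C)C)(C(C)C)C#C[C@@H]1CC=C(Cl)CO1
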